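## The problem

Atom numbers are those of the spiro[5.5]undecane name of the target 17 and stay with the same carbons in every precursor. Ring B is C1–C6 (C1 carries =CH2, C3 OH, C4 Br, C5 two methyls), ring A is C6–C11 (C8 Br, C9 Cl and CH3), and C6 is the spiro atom.

- The bond C5–C6 joins two quaternary carbons and resists formation most.
- C6 has four carbon neighbours (C1, C5, C7H2, C11H2) and is a stereocentre only through substituents further out. The pair C8/C9 and the pair C3/C4 therefore cannot control each other. Relay works inside each ring (C6 to C9 and C8, C4 to C3) but not between the rings, so two independent sources of absolute configuration are needed.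
- In the chair of ring A the bulky C5 is equatorial and C1 axial, which makes Br-8 and Cl-9 trans-diequatorial and the C9 methyl axial. Anti addition of BrCl to a C8=C9 alkene gives diaxial products. With C5–C6 in place this would put bromine syn-axial to C1 or C5, so late halogenation is stereoelectronically mismatched.
- Ring B holds a cis bromohydrin (neopentyl Br-4 equatorial, OH-3 axial) next to an exocyclic alkene that acid moves into the ring. The tertiary chloride and both secondary bromides do not survive strong base, reducing metals or ionising acid.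
- The feature that makes the key step possible is that C1 stands on ring A 1,4-cis to Cl-9 and trans to Br-8. An oxygen carried by C1 (C1 as a carboxyl carbon) can therefore reach C9 across ring A from inside, anti to a bromonium ion on C8–C9.
- A second feature serves the end: C1(=CH2)–C2H2–C3H(OH) is the retron of a type 2 carbonyl-ene reaction, and C4 is then the only alpha-carbon of the aldehyde.

## Retrosynthesis

**C2–C3 (17 to 15).**
- Cutting this unhindered bond removes ring B, the C3 stereocentre, the free hydroxyl and the exocyclic alkene in one move. It leaves the monocyclic bromo aldehyde 15.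
- The neighbouring cuts (C5–C6, C4–C5) would have to be made between fully substituted carbons in the presence of all halogens.
- The forward ene reaction must give the axial OH cis to Br-4 and keep the alkene exocyclic.

**C4–Br (15 to 14).**
- C4 is the only enolisable position of aldehyde 14, so there is no regiochemical question.
- Ring A cannot bias C4, so the forward bromination must be controlled by a chiral amine catalyst. This is the second source of chirality.

**Functional groups at C3 and C1 (14 to 13 to 12).**
- The aldehyde comes from the vinyl group of 13, and the isopropenyl group from the acetyl group of 12.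
- Both forward steps must be non-basic and must distinguish a monosubstituted alkene from a 1,1-disubstituted one.

**C9–Cl (12 to 11 to 10).**
- The tertiary chloride is traced to a C9–O bond tied back to C1, first as enol ether 11 and then as lactone 10.
- The oxygen leaves as the ketone oxygen of 12 while Br-8, anti to it, guards the configuration.
- The forward step must exchange O for Cl with retention and without loss of a proton.

**C9–O and C8–Br (10 to 9, key step).**
- Both bonds are cut at once, which gives the cyclohexene acid 9 with C6 as its only stereocentre.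
- Against BrCl addition to a spirocycle, this cut needs no conformational bias. The tether fixes C9, and anti opening fixes C8.

**C9–CH3 and the C8=C9 position (9 to 8 to 6).**
- The methyl group is removed to enol triflate 8, and the double bond to ketone 6.
- 6 has a mirror plane through C6 and C9 and no stereocentre.
- The forward deprotonation must choose between two enantiotopic axial protons. This is the first source of chirality.

**C5–C6 (6 to 3 to 1 + 2).**
- In the mirror-symmetric series the hindered bond can be cut as a [3,3] shift of the prenyl ester 3, made from acid 1 and prenol 2.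
- Neither enolate geometry nor facial selectivity matters, which is not so for any precursor with an unsymmetrical ring A.

## Roads not taken

**Alternative 1:** cut C6–C7 and C10–C11 (the most obvious).
- The forward key step is a Diels–Alder reaction of isoprene with the ring B enone A1 to give spiro ketone A2. Ring B is then elaborated to diene A3, and BrCl is added last.
- The dienophile carbon C6 is flanked by C5Me2. A catalyst would have to set a stereocentre whose ring arms differ only at remote atoms.
- The last step is the mismatched one. In A3 the chair-like anti opening with chloride at the tertiary C9 puts Br-8 syn-axial to C1 and leads to the wrong diastereomer. The right one needs a twist-boat or an axial C5. The C1 methylidene group also competes for Br+.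
- The chosen plan makes both halogen centres follow from C6 by geometry.

**Alternative 2:** cut C5–C6 together with C4–Br.
- The forward key step is a biomimetic bromonium-induced cyclisation of the bisabolene-type alcohol A4.
- In a chair transition state the relation between C4 and C6 depends on the geometry of the tetrasubstituted C1=C6 alkene. Its two ring arms differ only at C8, so that geometry cannot be made selectively.
- Br+ would attack the tetrasubstituted alkene before the oxygen-deactivated C4=C5 alkene, and proton loss from the C1 cation is not regioselective.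
- The chosen plan forms C5–C6 while ring A is symmetric and installs Br-4 where only one position can react.

**Alternative 3:** cut C6–C7.
- The forward key step activates the primary alcohol of bromochloride A5, which is available by catalytic enantioselective bromochlorination of the allylic alcohol. Ring A then closes by attack of the tetrasubstituted ring B alkene on C7, assisted by Br-8, to give A6.
- The closure is attractive because bromine anti to the forming bond ends up equatorial. However, A6 has no handle for OH-3 and Br-4.
- If these groups are installed first, C7 must enter cis to Br-4, that is syn-axial to it in the chair-like attack.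
- If they are installed afterwards from a C3 ketone, nothing relates C4 to C6.

Key step: step 5

Remark: the sense of induction of the chiral lithium amide (step 3) and of the pyrrolidine catalyst (step 10) is assigned from the accepted models; both reagents are available as either antipode.

## Steps

Step 1
Reactants: 1 1,4-dioxaspiro[4.5]decane-8-carboxylic acid; 2 3-methylbut-2-en-1-ol (prenol)
Product: 3 3-methylbut-2-en-1-yl 1,4-dioxaspiro[4.5]decane-8-carboxylate
Conditions: DCC, DMAP (cat.), CH2Cl2, 0 °C to rt
Reagents that add atoms: none
Why: Steglich esterification of an unhindered secondary acid with a primary allylic alcohol; the ketal is inert and no stereocentre is involved.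

Step 2
Reactants: 3 3-methylbut-2-en-1-yl 1,4-dioxaspiro[4.5]decane-8-carboxylate
Product: 6 1-(2-methylbut-3-en-2-yl)-4-oxocyclohexane-1-carboxylic acid (achiral), via silyl ketene acetal 4 (not isolated), via trimethylsilyl ester 5 (not isolated)
Conditions: LDA, THF, −78 °C; TMSCl, −78 °C to reflux; then 1 M HCl, THF, rt
Reagents that add atoms: chlorotrimethylsilane C[Si](C)(C)Cl (silyl group of 4 and 5); water O (ketone oxygen of 6)
Why: Ireland–Claisen rearrangement, the standard reaction type for vicinal quaternary carbons, joins C5 to C6 through a six-membered transition state. The C9 ketal keeps a mirror plane through C6 and C9, so 4 has no E/Z isomers and C6 is not yet a stereocentre, and no selectivity is needed. Aqueous acid then frees the acid and the ketone.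

Step 3
Reactants: 6 1-(2-methylbut-3-en-2-yl)-4-oxocyclohexane-1-carboxylic acid
Product: 8 (1S)-1-(2-methylbut-3-en-2-yl)-4-[(trifluoromethyl)sulfonyloxy]cyclohex-3-ene-1-carboxylic acid, via dilithium enolate carboxylate 7 (not isolated)
Conditions: (S,S)-bis(1-phenylethyl)amine, n-BuLi (2.2 equiv each), LiCl, THF, −78 °C; add 6; then PhNTf2, −78 to 0 °C; dilute HCl work-up
Reagents that add atoms: n-butyllithium [Li]CCCC (lithium of 7); N-phenylbis(trifluoromethanesulfonimide) O=S(=O)(N(c1ccccc1)S(=O)(=O)C(F)(F)F)C(F)(F)F
Why: Enantioselective deprotonation of a conformationally locked 4,4-disubstituted cyclohexanone (tert-alkyl group equatorial) by a C2-symmetric chiral lithium amide, the first equivalent forming the carboxylate. Removal of the axial proton at C8 rather than its enantiotopic partner at C10 turns C6 into a stereocentre, and the enolate is trapped as the enol triflate. By analogy with 4-tert-butylcyclohexanone the (S,S)-amide should give the enantiomer drawn.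

Step 4
Reactants: 8 (1S)-1-(2-methylbut-3-en-2-yl)-4-[(trifluoromethyl)sulfonyloxy]cyclohex-3-ene-1-carboxylic acid
Product: 9 (1S)-4-methyl-1-(2-methylbut-3-en-2-yl)cyclohex-3-ene-1-carboxylic acid
Conditions: MeMgBr (3 equiv), Fe(acac)3 (cat.), THF/NMP, −20 °C; dilute HCl work-up
Reagents that add atoms: methylmagnesium bromide C[Mg]Br
Why: Iron-catalysed Kumada-type coupling of an alkenyl triflate with MeMgBr, which is fast at low temperature. The hindered carboxylate and the unactivated vinyl group are left alone, and C6 is untouched.

Step 5
Reactants: 9 (1S)-4-methyl-1-(2-methylbut-3-en-2-yl)cyclohex-3-ene-1-carboxylic acid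
Product: 10 (1R,4S,6R)-6-bromo-1-methyl-4-(2-methylbut-3-en-2-yl)-2-oxabicyclo[2.2.2]octan-3-one
Conditions: NBS, CH2Cl2, 0 °C, dark
Reagents that add atoms: N-bromosuccinimide O=C1CCC(=O)N1Br
Why: NBS transfers Br+ reversibly to both faces of the C8=C9 bond, but only the bromonium ion on the face away from C1 can be opened from inside, so the other one reverts. The carboxyl oxygen attacks the tertiary, more cationic C9 through a boat of ring A in which the C1 bridge takes the flagpole positions and the bulky C5 group and the C9 methyl the bowsprit positions. This closes the six-membered lactone ring O–C1–C6–C11–C10–C9 (6-exo with respect to C8–C9) of a 2-oxabicyclo[2.2.2]octanone. The closest known reaction types are the halolactonisation of 4-methylcyclohex-3-ene-1-carboxylic acids and the bromoetherification of alpha-terpineol to the 2-bromo-1,8-cineole skeleton, which has the same ring sizes and the same choice of carbon. C9 is set by the tether (its oxygen must be cis to C1 across ring A), and C8 is set by the anti opening (Br anti to O, hence cis to C5), so both follow from C6 alone. The step needs site selectivity, secured by the much higher nucleophilicity of the trisubstituted ring alkene over the neopentyl vinyl group. It also needs attack at C9 rather than 5-exo attack at C8, secured by the positive charge at the tertiary carbon.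

Step 6
Reactants: 10 (1R,4S,6R)-6-bromo-1-methyl-4-(2-methylbut-3-en-2-yl)-2-oxabicyclo[2.2.2]octan-3-one
Product: 11 (1R,4S,6R)-6-bromo-1-methyl-3-methylidene-4-(2-methylbut-3-en-2-yl)-2-oxabicyclo[2.2.2]octane
Conditions: Cp2TiMe2, toluene, 70 °C, dark
Reagents that add atoms: dimethyltitanocene [CH3-].[CH3-].[Ti+4].c1cc[cH-]c1.c1cc[cH-]c1
Why: Carbonyl methylenation of lactones with Cp2TiMe2 (through Cp2Ti=CH2) is the standard route to exocyclic enol ethers. The reagent is neither basic nor strongly Lewis acidic, so the secondary bromide and the tertiary C9–O bond survive and no stereocentre is touched.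

Step 7
Reactants: 11 (1R,4S,6R)-6-bromo-1-methyl-3-methylidene-4-(2-methylbut-3-en-2-yl)-2-oxabicyclo[2.2.2]octane
Product: 12 1-[(1S,3R,4R)-3-bromo-4-chloro-4-methyl-1-(2-methylbut-3-en-2-yl)cyclohexyl]ethan-1-one
Conditions: HCl (1 equiv, Et2O solution), Bu4NCl, CH2Cl2, −78 to −20 °C
Reagents that add atoms: hydrogen chloride Cl
Why: Proposed new method: protonation of the enol ether at its CH2 terminus gives an oxocarbenium ion whose tertiary C9–O bond lies anti-periplanar to C8–Br, so it should ionise with bromine participation, releasing a neutral methyl ketone and the strain of the boat; chloride then opens the bromonium ion at the tertiary C9 from the face that the oxygen left (overall retention: Cl cis to C1, trans to Br), and ring A relaxes to the chair with C5, Br and Cl equatorial; the closest known reaction types are the acid cleavage of tert-alkyl enol ethers and tert-alkyl esters to tert-alkyl chlorides and substitution with retention through neighbouring bromine.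

Step 8
Reactants: 12 1-[(1S,3R,4R)-3-bromo-4-chloro-4-methyl-1-(2-methylbut-3-en-2-yl)cyclohexyl]ethan-1-one
Product: 13 (1R,2R,4R)-2-bromo-1-chloro-1-methyl-4-(2-methylbut-3-en-2-yl)-4-(prop-1-en-2-yl)cyclohexane
Conditions: Cp2TiMe2, toluene, 75 °C, dark
Reagents that add atoms: dimethyltitanocene [CH3-].[CH3-].[Ti+4].c1cc[cH-]c1.c1cc[cH-]c1
Why: Titanium-mediated methylenation of a hindered, enolisable methyl ketone. It avoids the basic ylide of a Wittig reaction and zinc-based reagents, which would eliminate HX or reduce the vicinal dihalide.

Step 9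
Reactants: 13 (1R,2R,4R)-2-bromo-1-chloro-1-methyl-4-(2-methylbut-3-en-2-yl)-4-(prop-1-en-2-yl)cyclohexane
Product: 14 3-[(1R,3R,4R)-3-bromo-4-chloro-4-methyl-1-(prop-1-en-2-yl)cyclohexyl]-3-methylbutanal
Conditions: PdCl2(PhCN)2, CuCl2·2H2O, AgNO2 (all cat.), O2 (1 atm), t-BuOH/MeNO2, rt
Reagents that add atoms: dioxygen O=O
Why: Nitrite-modified, aldehyde-selective Wacker oxidation, a reaction type established for vinyl groups on quaternary carbons, places oxygen on the terminal carbon C3. The hindered 1,1-disubstituted isopropenyl group binds palladium poorly and stays, and the conditions are neutral.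

Step 10
Reactants: 14 3-[(1R,3R,4R)-3-bromo-4-chloro-4-methyl-1-(prop-1-en-2-yl)cyclohexyl]-3-methylbutanal
Product: 15 (2R)-2-bromo-3-[(1R,3R,4R)-3-bromo-4-chloro-4-methyl-1-(prop-1-en-2-yl)cyclohexyl]-3-methylbutanal
Conditions: (R)-2-{bis[3,5-bis(trifluoromethyl)phenyl][(trimethylsilyl)oxy]methyl}pyrrolidine (cat.), PhCO2H (cat.), 4,4-dibromo-2,6-di-tert-butylcyclohexa-2,5-dien-1-one, H2O (trace), CH2Cl2/pentane, −40 °C; cold filtration through silica, used at once
Reagents that add atoms: 4,4-dibromo-2,6-di-tert-butylcyclohexa-2,5-dien-1-one O=C1C(C(C)(C)C)=CC(Br)(Br)C=C1C(C)(C)C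
Why: Enamine-catalysed alpha-bromination of aldehydes, known also for aldehydes with a quaternary beta-carbon. The shielding group of the (R)-catalyst leaves one face of the E-enamine open and sets C4 as R regardless of the remote ring A centres. The mild bromine donor reacts with the enamine and not with the isopropenyl group.

Step 11
Reactants: 15 (2R)-2-bromo-3-[(1R,3R,4R)-3-bromo-4-chloro-4-methyl-1-(prop-1-en-2-yl)cyclohexyl]-3-methylbutanal
Product: 17 (3S,4R,6R,8R,9R)-4,8-dibromo-9-chloro-5,5,9-trimethyl-1-methylidenespiro[5.5]undecan-3-ol, via aluminium alkoxide 16 (not isolated)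
Conditions: Me2AlCl (1.5 equiv), CH2Cl2, −78 °C; aqueous NaHCO3 work-up
Reagents that add atoms: dimethylaluminium chloride C[Al](C)Cl (aluminium group of 16)
Why: Type 2 intramolecular carbonyl-ene reaction of an activated alpha-halo aldehyde, helped by the gem-dialkyl effect of C5 and C6, closes ring B at the unhindered C2–C3 bond. In the chair transition state Br-4 is equatorial and anti to the forming bond, and the aluminium-bound oxygen must be axial to take a hydrogen from the methyl group. This gives the axial OH-3 cis to bromine and, by the same hydrogen transfer, only the exocyclic alkene. Me2AlCl removes the proton as methane, so chloride, bromides and alkene see no acid.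

## Compound list

1 | 1,4-dioxaspiro[4.5]decane-8-carboxylic acid | OC(=O)C1CCC2(CC1)OCCO2 | starting material
2 | 3-methylbut-2-en-1-ol (prenol) | CC(C)=CCO | starting material
3 | 3-methylbut-2-en-1-yl 1,4-dioxaspiro[4.5]decane-8-carboxylate | CC(C)=CCOC(=O)C1CCC2(CC1)OCCO2 | intermediate
4 | 8-{[(3-methylbut-2-en-1-yl)oxy][(trimethylsilyl)oxy]methylidene}-1,4-dioxaspiro[4.5]decane | CC(C)=CCOC(O[Si](C)(C)C)=C1CCC2(CC1)OCCO2 | intermediate
5 | trimethylsilyl 8-(2-methylbut-3-en-2-yl)-1,4-dioxaspiro[4.5]decane-8-carboxylate | C=CC(C)(C)C1(CCC2(CC1)OCCO2)C(=O)O[Si](C)(C)C | intermediate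
6 | 1-(2-methylbut-3-en-2-yl)-4-oxocyclohexane-1-carboxylic acid | C=CC(C)(C)C1(CCC(=O)CC1)C(=O)O | intermediate
7 | dilithium (1S)-1-(2-methylbut-3-en-2-yl)-4-oxidocyclohex-3-ene-1-carboxylate | [Li+].[Li+].C=CC(C)(C)[C@]1(C(=O)[O-])CCC([O-])=CC1 | intermediate
8 | (1S)-1-(2-methylbut-3-en-2-yl)-4-[(trifluoromethyl)sulfonyloxy]cyclohex-3-ene-1-carboxylic acid | C=CC(C)(C)[C@]1(C(=O)O)CCC(OS(=O)(=O)C(F)(F)F)=CC1 | intermediate
9 | (1S)-4-methyl-1-(2-methylbut-3-en-2-yl)cyclohex-3-ene-1-carboxylic acid | C=CC(C)(C)[C@]1(C(=O)O)CCC(C)=CC1 | intermediate
10 | (1R,4S,6R)-6-bromo-1-methyl-4-(2-methylbut-3-en-2-yl)-2-oxabicyclo[2.2.2]octan-3-one | C=CC(C)(C)[C@@]12CC[C@@](C)(OC1=O)[C@H](Br)C2 | intermediate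
11 | (1R,4S,6R)-6-bromo-1-methyl-3-methylidene-4-(2-methylbut-3-en-2-yl)-2-oxabicyclo[2.2.2]octane | C=CC(C)(C)[C@@]12CC[C@@](C)(OC1=C)[C@H](Br)C2 | intermediate
12 | 1-[(1S,3R,4R)-3-bromo-4-chloro-4-methyl-1-(2-methylbut-3-en-2-yl)cyclohexyl]ethan-1-one | C=CC(C)(C)[C@]1(C(C)=O)CC[C@@](C)(Cl)[C@H](Br)C1 | intermediate
13 | (1R,2R,4R)-2-bromo-1-chloro-1-methyl-4-(2-methylbut-3-en-2-yl)-4-(prop-1-en-2-yl)cyclohexane | C=CC(C)(C)[C@]1(C(C)=C)CC[C@@](C)(Cl)[C@H](Br)C1 | intermediate
14 | 3-[(1R,3R,4R)-3-bromo-4-chloro-4-methyl-1-(prop-1-en-2-yl)cyclohexyl]-3-methylbutanal | O=CCC(C)(C)[C@]1(C(C)=C)CC[C@@](C)(Cl)[C@H](Br)C1 | intermediate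
15 | (2R)-2-bromo-3-[(1R,3R,4R)-3-bromo-4-chloro-4-methyl-1-(prop-1-en-2-yl)cyclohexyl]-3-methylbutanal | O=C[C@H](Br)C(C)(C)[C@]1(C(C)=C)CC[C@@](C)(Cl)[C@H](Br)C1 | intermediate
16 | chloro(methyl)aluminium alkoxide of 17 | C=C1C[C@H](O[Al](C)Cl)[C@H](Br)C(C)(C)[C@@]12CC[C@@](C)(Cl)[C@H](Br)C2 | intermediate
17 | (3S,4R,6R,8R,9R)-4,8-dibromo-9-chloro-5,5,9-trimethyl-1-methylidenespiro[5.5]undecan-3-ol | C=C1C[C@H](O)[C@H](Br)C(C)(C)[C@@]12CC[C@@](C)(Cl)[C@H](Br)C2 | target

## Step count and least certain steps

Total step count: 11. Longest linear sequence: 11 (steps 1 to 11).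

**Step 7 (proposed new method).**
- The likeliest failure is loss of a proton from the bromine-bridged tertiary cation in place of chloride capture, because the cation is hindered and chloride is a weak nucleophile in CH2Cl2. Slow methylenation of the hindered lactone in step 6 would block the same passage.
- The fallback sets out from 10, returns at 12, and bypasses steps 6 and 7 with known chemistry.
- Dry HCl with ZnCl2 in CH2Cl2 cleaves the tertiary alkyl–oxygen bond of the lactone, again with Br-8 anti to the leaving oxygen. This gives the chloro acid F1.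
- Oxalyl chloride with catalytic DMF gives the acid chloride F2.
- Negishi acylation with Me2Zn and Pd(PPh3)4 at 0 °C then gives 12.

**Step 5 (key step).**
- The likeliest failure is attack of the carboxyl oxygen at C8 in the 5-exo mode. The five-membered lactone forms through a chair, whereas closure at C9 needs a boat.
- The fallback sets out from 9, returns at 13, and replaces the carboxyl oxygen by a tertiary hydroxyl, for which closure at the tertiary carbon has the closest precedent.
- MeLi (excess) gives the methyl ketone F3, and MeMgCl with CeCl3 gives the tertiary alcohol F4.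
- NBS gives the bromo ether F5, and dry HCl opens both tertiary C–O bonds to the dichloride F6.
- Solvolysis in hexafluoroisopropanol with 2,6-lutidine removes HCl only from the unhindered-to-ionise side-chain chloride. That chloride can eliminate in one direction only, because C6 is quaternary, and the product is 13.

**Step 3.**
- The likeliest failure is poor discrimination between the enantiotopic protons. The axial lithium carboxylate is syn-axial to both of them and may bind the amide.
- Partial sulfonylation of the carboxylate would also consume reagent.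
- The fallback sets out from 6, returns at 9, and replaces deprotonation by catalytic alkene isomerisation.
- Wittig methylenation with excess Ph3P=CH2 gives the still achiral methylidene acid F7.
- A chiral cobalt hydride catalyst (from CoCl2, a chiral oxazoline–iminopyridine ligand and NaBHEt3) then moves the double bond into the ring toward one of the two enantiotopic CH2 groups.

**Step 10.**
- The likeliest failures are slow enamine formation next to two quaternary carbons and epimerisation of the product through its enamine or enol, which would erode the C4 configuration.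
- The fallback sets out from 14, returns at 15, and uses an auxiliary in place of a catalyst.
- Pinnick oxidation gives the acid F8.
- The mixed pivalic anhydride and lithiated (R)-4-benzyl-1,3-oxazolidin-2-one give the imide F9.
- Bu2BOTf and i-Pr2NEt followed by NBS give the bromo imide F10.
- LiBH4 gives the bromo alcohol F11, and DMP oxidation gives 15.

**Step 11.**
- The likeliest failure is a shift from the closed transition state to a stepwise addition. The axial aluminium-bound oxygen is syn-axial to a C5 methyl group, so facial selectivity at C3 could become poor.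
- The fallback sets out from 15, returns at 17, and sets C3 by hydride delivery instead of by C–C bond formation.
- The cyclisation product enriched in the C3 epimer F12 is oxidised with DMP to the bromo ketone F13.
- DIBAL-H at −78 °C attacks F13 from the equatorial side, because the axial path is blocked by the axial C5 methyl group. This gives the axial alcohol 17.

## Further compounds

F1 | step 7 | (1S,3R,4R)-3-bromo-4-chloro-4-methyl-1-(2-methylbut-3-en-2-yl)cyclohexane-1-carboxylic acid | C=CC(C)(C)[C@]1(C(=O)O)CC[C@@](C)(Cl)[C@H](Br)C1
F2 | step 7 | (1S,3R,4R)-3-bromo-4-chloro-4-methyl-1-(2-methylbut-3-en-2-yl)cyclohexane-1-carbonyl chloride | C=CC(C)(C)[C@]1(C(=O)Cl)CC[C@@](C)(Cl)[C@H](Br)C1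
F3 | step 5 | 1-[(1S)-4-methyl-1-(2-methylbut-3-en-2-yl)cyclohex-3-en-1-yl]ethan-1-one | C=CC(C)(C)[C@]1(C(C)=O)CCC(C)=CC1
F4 | step 5 | 2-[(1S)-4-methyl-1-(2-methylbut-3-en-2-yl)cyclohex-3-en-1-yl]propan-2-ol | C=CC(C)(C)[C@]1(C(C)(C)O)CCC(C)=CC1
F5 | step 5 | (1R,4S,6R)-6-bromo-1,3,3-trimethyl-4-(2-methylbut-3-en-2-yl)-2-oxabicyclo[2.2.2]octane | C=CC(C)(C)[C@@]12CC[C@@](C)(OC1(C)C)[C@H](Br)C2
F6 | step 5 | (1R,2R,4S)-2-bromo-1-chloro-4-(2-chloropropan-2-yl)-1-methyl-4-(2-methylbut-3-en-2-yl)cyclohexane | C=CC(C)(C)[C@]1(C(C)(C)Cl)CC[C@@](C)(Cl)[C@H](Br)C1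
F7 | step 3 | 4-methylidene-1-(2-methylbut-3-en-2-yl)cyclohexane-1-carboxylic acid | C=CC(C)(C)C1(CCC(=C)CC1)C(=O)O
F8 | step 10 | 3-[(1R,3R,4R)-3-bromo-4-chloro-4-methyl-1-(prop-1-en-2-yl)cyclohexyl]-3-methylbutanoic acid | OC(=O)CC(C)(C)[C@]1(C(C)=C)CC[C@@](C)(Cl)[C@H](Br)C1
F9 | step 10 | (4R)-4-benzyl-3-{3-[(1R,3R,4R)-3-bromo-4-chloro-4-methyl-1-(prop-1-en-2-yl)cyclohexyl]-3-methylbutanoyl}-1,3-oxazolidin-2-one | O=C(CC(C)(C)[C@]1(C(C)=C)CC[C@@](C)(Cl)[C@H](Br)C1)N2[C@H](Cc3ccccc3)COC2=O
F10 | step 10 | (4R)-4-benzyl-3-{(2R)-2-bromo-3-[(1R,3R,4R)-3-bromo-4-chloro-4-methyl-1-(prop-1-en-2-yl)cyclohexyl]-3-methylbutanoyl}-1,3-oxazolidin-2-one | O=C([C@H](Br)C(C)(C)[C@]1(C(C)=C)CC[C@@](C)(Cl)[C@H](Br)C1)N2[C@H](Cc3ccccc3)COC2=O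
F11 | step 10 | (2R)-2-bromo-3-[(1R,3R,4R)-3-bromo-4-chloro-4-methyl-1-(prop-1-en-2-yl)cyclohexyl]-3-methylbutan-1-ol | OC[C@H](Br)C(C)(C)[C@]1(C(C)=C)CC[C@@](C)(Cl)[C@H](Br)C1
F12 | step 11 | (3R,4R,6R,8R,9R)-4,8-dibromo-9-chloro-5,5,9-trimethyl-1-methylidenespiro[5.5]undecan-3-ol | C=C1C[C@@H](O)[C@H](Br)C(C)(C)[C@@]12CC[C@@](C)(Cl)[C@H](Br)C2
F13 | step 11 | (4R,6R,8R,9R)-4,8-dibromo-9-chloro-5,5,9-trimethyl-1-methylidenespiro[5.5]undecan-3-one | C=C1CC(=O)[C@H](Br)C(C)(C)[C@@]12CC[C@@](C)(Cl)[C@H](Br)C2
A1 | alternative 1 | 3,3-dimethyl-2-methylidenecyclohexan-1-one | C=C1C(=O)CCCC1(C)C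
A2 | alternative 1 | 5,5,9-trimethylspiro[5.5]undec-8-en-1-one, C6 as in 17 | O=C1CCCC(C)(C)[C@@]12CCC(C)=CC2
A3 | alternative 1 | 4-bromo-5,5,9-trimethyl-1-methylidenespiro[5.5]undec-8-en-3-ol, C3, C4 and C6 as in 17 | C=C1C[C@H](O)[C@H](Br)C(C)(C)[C@@]12CCC(C)=CC2
A4 | alternative 2 | 1-[(3R,4R)-3-bromo-4-chloro-4-methylcyclohexylidene]-1,5-dimethylhex-4-en-3-ol type alcohol with the chain cis to C11 | CC(C)=C[C@@H](O)C/C(C)=C1\CC[C@@](C)(Cl)[C@H](Br)C1
A5 | alternative 3 | (2R,3R)-2-bromo-3-chloro-3-methyl-5-(2,6,6-trimethylcyclohex-1-en-1-yl)pentan-1-ol | CC1=C(CC[C@@](C)(Cl)[C@H](Br)CO)C(C)(C)CCC1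
A6 | alternative 3 | 8-bromo-9-chloro-5,5,9-trimethyl-1-methylidenespiro[5.5]undecane, C6, C8 and C9 as in 17 | C=C1CCCC(C)(C)[C@@]12CC[C@@](C)(Cl)[C@H](Br)C2
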